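- The dawn run, with 0.15 M of scavenger, showed free substrate climbing from 8% to 23% while first and double product stayed near 11% and 26%. The noon flask has the same charges but 0.075 M of scavenger, and I had to carry it on to 20 min.

| flask | substrate | partner | scavenger | remark | time |
|---|---|---|---|---|---|
| noon | 0.050 M | 0.055 M | 0.075 M | the very flask that is asked about, followed so far |  |
| dawn | 0.050 M | 0.055 M | 0.15 M | run made earlier |  |
| flask | 0.050 M | 0.0550 M | 0.0750 M |  | 20 min |

- noon (time / min: substrate / %, first product / %, double product / %): 0.833: 17, 20, 16; 2.00: 10, 13, 25; 4.00: 10, 7, 22; 6.00: 9, 8, 25
- dawn (time / min: substrate / %, first product / %, double product / %): 2.00: 8, 10, 24; 4.00: 12, 10, 28; 6.00: 17, 10, 27; 8.00: 23, 11, 26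

(readings scatter by 1.5 percentage points)

1. amount of substrate at 20 min, in percent of the substrate charged
2. amount of first product at 20 min, in percent of the substrate charged
3. amount of double product at 20 min, in percent of the substrate charged
4. amount of triple product at 20 min, in percent of the substrate charged

- a reading of substrate is of its free form alone

- I assumed that partner, the limiting reagent, ends in products holding one, two and three partners. The noon flask's partner ratio of 110% and its last readings of first and double product then leave triple product at 17.3%.
- I called 49.7% the substrate ceiling, the charge minus the three products.
- One extreme noon flask frees nothing more and keeps substrate at 9%. The other frees the whole gap of 41 percentage points and reaches the ceiling.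
- The dawn run's ceiling, 47.3%, assumed to hold from its first reading on, gives a gap shrinking from 39 points to 24 points, so I read a rough decay constant of 0.0800 /min from these scattered readings.
- I assumed that constant scales with scavenger, so noon, at half the scavenger, decays at half the pace. Noon substrate looked flat so far, so I started the decay from its last reading, which is a judgement. My reckoning gave 26.4% substrate at 20 min.
- The forecast gave substrate 18%, first product 9%, double product 24% and triple product 18%, holding that “the scavenger slowly frees it”. Its substrate is lower than mine.
- The noon flask gave substrate 26.5%, first product 7.84%, double product 24.3% and triple product 17.9%.

    scavenger + released group → scavenged by-product (k = 12.3 /M/min)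
    partner + first product → double product + released group (k = 37.7 /M/min)
    substrate + released group ⇌ idle adduct, settled at all times (K = 802 /M)
    partner + double product → triple product + released group (k = 12.0 /M/min)
    substrate + partner → first product + released group (k = 24.8 /M/min)

- In the noon flask the half-life of first product by its partner step alone, at charged concentrations, was 0.33 min, short against 20 min, while scavenger's half-life by its capture step at 20 min was far longer, 51 min. At 20 min partner stood at 0% and idle adduct at 23.5%, with free substrate below the ceiling of 49.7%, and after 200 min substrate stood at 48.7%.
- In the neighbour charged with 0.20 M of substrate, partner is 27.5% of the substrate charge, and with first product 17.4% and double product 4.66% the ceiling reckons 77.7%. That flask gave free substrate 55.3% and idle adduct 22.3% at 20.0 min.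

(Readings and results stem from a simulated flask on assumed constants, noise included.)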